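- A small charge of solid substrate sits under a held gas phase, and we want the product standing at the asked time.

| setting | beta | alpha | flask |
|---|---|---|---|
| solid substrate | 1.7 M | 2.6 M | 1.2 M |
| gas phase | 51 mM (held) | 51 mM (held) | 51 mM (held) |
| remark | run made earlier | run made earlier |  |
| time |  |  | 2.0 d |

| beta: time / h | beta: product / % | alpha: time / h | alpha: product / % |
|---|---|---|---|
| 3.00 | 0 | 8.00 | 2 |
| 10.0 | 7 | 15.0 | 1 |
| 15.0 | 3 | 25.0 | 6 |
| 25.0 | 8 | 30.0 | 8 |
| 40.0 | 12 | 40.0 | 9 |
| 50.0 | 19 | 50.0 | 10 |

(each reading ± 2 percentage points)

- solid substrate is a solid; its amount is given per volume of the solution
- at the start none of the gas phase is in solution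
- at the start none of the solid substrate is in solution

- the product standing at 2.0 d, as a percentage of the solid substrate charged
- the change that raises the amount of product at 2.0 d, in percent of the solid substrate charged most ("none" if none brings more than 2 percentage points) (east / north-west / north-east / north / none)
- amount of product at 2.0 d, in percent of the solid substrate charged, after north

- east: doubling the transfer coefficient of the gas phase, all else as stated
- north-west: doubling the saturation concentration of gas phase, all else as stated
- north-east: doubling the dissolution coefficient of the solid substrate, all else as stated
- north: doubling the solubility of the solid substrate, all else as stated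

- We start with the main step by itself. A first-order step turns the same share of any charge in a given time, yet at 50.0 h the beta run shows 19% and the alpha run 10%, although alpha holds more solid.
- Now we add dissolution. If the solution stays at a limited level while solid lies undissolved, the step gets the same feed at any charge, like a tank with a constant outlet, so we count c(product) instead of percent. The mean making rate, c(product) at the last reading divided by its time, is 0.00646 M/h for beta and 0.00520 M/h for alpha. We carry their mean, 0.00583 M/h, taken as zero order in the charge.
- Then we add the rest, the start-up. At 15.0 h the mean line gives 0.0874 M, but the beta reading is 0.0510 M, one reading with a scatter of 2 percentage points. The mean runs from the start to the last reading, so it contains any slow start, and our flask is read at 48 h, near 50.0 h.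
- Our own reckoning for the flask is the rate times the time over the charge, 23.3%, give or take 2.5 points from the gap between the runs.
- The forecast, which differs slightly, says 22%, best change north-west, and 23% after north: “I guess gas-transfer limitation, so north changes little”.
- The flask gives 24.2%, best change north-west, and 38.8% after north.

    gas phase ⇌ dissolved gas, rate k1*(csat - [dissolved gas]) (kL = 2.56 × 10⁻⁴ /s)
    starting material + dissolved gas → product (k = 9.35 × 10⁻⁵ /M/s)
    starting material ⇌ dormant form (K = 2.59, k = 1.45 × 10⁻⁶ /s)
    solid substrate ⇌ starting material, rate k4*(cs4 - [starting material]) while solid is left; crystals form when [starting material] > cs4 (solubility = 0.490 M, k = 6.02 × 10⁻⁵ /s)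

- The forecast parts from the flask at north, which lifts the flask's mean rate to 0.00970 M/h. At 1.00 d starting material stands at 91.3% of saturation. Taking away its low solubility, which also sets how fast it dissolves, gives 41.6% against 24.2%; this is part of the shortfall, together with the early reading, since ten times later the flask holds 84.9%.
- For the neighbour flask with 0.48 M of solid substrate, the mean rate gives 58.3%. The computed flask gives 44.7%, with solid at 0% and starting material at 0.196 M, below its saturation of 0.49 M.

All runs are calculated with made-up constants.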